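The 14-membered ring is numbered from the ester-bearing carbon (C1) through the stereocentre (C4) and is opened at C12–C13. C13–C14–C1(CO2Me) is a 2-alkylidene glutarate residue and C11=C12 an E-2-methylalkenyl unit, so C13 can be a primary radical released from a carboxylic acid and C12 the CH end of an alkenyl iodide. A nickel-electrocatalytic decarboxylative alkenylation of the seco redox-active ester closes the ring in one operation, forming the C(sp2)–C(sp3) bond with retention of alkene geometry. The linear precursor grows from geranyl bromide: alkyne carboalumination sets C11=C12, a Johnson–Claisen rearrangement transfers the chirality of an (R)-allylic alcohol to C4, and a Horner–Wadsworth–Emmons reaction attaches the glutarate.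

Key step: step 12

Step 1
Reactants: 1 geranyl bromide [(2E)-1-bromo-3,7-dimethylocta-2,6-diene]; 2 1-(trimethylsilyl)propyne
Product: 4 (5E)-6,10-dimethylundeca-5,9-dien-1-yne, via silylated enyne 3 (not isolated)
Conditions: 2, n-BuLi, THF, −78 °C; add 1, −78 °C → rt; then K2CO3, MeOH, rt
Reagents that add atoms: none
Why: Propargylic lithiation of the silyl-capped propyne and SN2 alkylation by the allylic bromide (the silyl group suppresses allenyl products and the E-alkene of 1 is untouched) builds the 1,5-enyne, and methanolic carbonate then removes the alkynyl silane (protodesilylation).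

Step 2
Reactants: 4 (5E)-6,10-dimethylundeca-5,9-dien-1-yne
Product: 6 (1E,5E)-1-iodo-2,6,10-trimethylundeca-1,5,9-triene, via alkenylalane 5 (not isolated)
Conditions: Me3Al, Cp2ZrCl2 (0.25 equiv), CH2Cl2, 0 °C → rt; then I2, THF, −30 → 0 °C
Reagents that add atoms: trimethylaluminium, C[Al](C)C; iodine, II
Why: Negishi zirconium-catalysed carboalumination adds methyl and aluminium syn across the terminal alkyne with methyl on the internal carbon, and iodinolysis of the C–Al bond with retention gives the E-alkenyl iodide while the two isolated trisubstituted alkenes are inert.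

Step 3
Reactants: 6 (1E,5E)-1-iodo-2,6,10-trimethylundeca-1,5,9-triene
Product: 8 (2E,6E,10E)-11-iodo-2,6,10-trimethylundeca-2,6,10-trienal, via allylic alcohol 7 (not isolated)
Conditions: SeO2 (cat.), t-BuOOH, salicylic acid (cat.), CH2Cl2, 0 °C → rt, to partial conversion; then MnO2, CH2Cl2, rt
Reagents that add atoms: tert-butyl hydroperoxide, CC(C)(C)OO; selenium dioxide, O=[Se]=O
Why: Riley-type SeO2 allylic oxidation (ene reaction then [2,3]-shift) attacks the E-methyl of the most accessible, most electron-rich terminal isopropylidene group (the iodoalkene is deactivated), and MnO2 then converges the alcohol/aldehyde mixture on the E-enal without touching non-allylic sites.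

Step 4
Reactants: 8 (2E,6E,10E)-11-iodo-2,6,10-trimethylundeca-2,6,10-trienal
Product: 10 (4R,5E,9E,13E)-14-iodo-5,9,13-trimethyltetradeca-1,5,9,13-tetraen-4-ol, via borinate ester 9 (not isolated)
Conditions: (+)-Ipc2B(allyl) (pentane solution), Et2O, −78 °C; then NaOH, H2O2, 0 °C → rt
Reagents that add atoms: (+)-B-allyldiisopinocampheylborane (the reagent derived from (−)-α-pinene), C=CCB([C@@H]1[C@@H](C)[C@@H]2C[C@H](C1)C2(C)C)[C@@H]1[C@@H](C)[C@@H]2C[C@H](C1)C2(C)C
Why: Brown allylboration through a closed chair transition state, in which the isopinocampheyl groups of the reagent derived from (−)-α-pinene direct allyl transfer to the re face of the aldehyde, sets the R carbinol centre; oxidative work-up frees the alcohol.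

Step 5
Reactants: 10 (4R,5E,9E,13E)-14-iodo-5,9,13-trimethyltetradeca-1,5,9,13-tetraen-4-ol
Product: 11 (5R,6E,10E,14E)-15-iodo-2,6,10,14-tetramethylpentadeca-2,6,10,14-tetraen-5-ol
Conditions: 2-methylbut-2-ene (excess), second-generation Grubbs catalyst (H2IMes)(PCy3)Cl2Ru=CHPh (cat.), CH2Cl2, 40 °C
Reagents that add atoms: 2-methylbut-2-ene, CC=C(C)C
Why: Olefin cross-metathesis with 2-methylbut-2-ene converts only the monosubstituted alkene into the isopropylidene (prenyl) terminus, since the trisubstituted alkenes and the iodoalkene are poor metathesis partners and the carbinol centre is not involved.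

Step 6
Reactants: 11 (5R,6E,10E,14E)-15-iodo-2,6,10,14-tetramethylpentadeca-2,6,10,14-tetraen-5-ol
Product: 14 ethyl (3R,6E,10E)-11-iodo-6,10-dimethyl-3-[(2E)-6-methylhepta-2,5-dien-2-yl]undeca-6,10-dienoate, via mixed orthoester 12 (not isolated), via ketene acetal 13 (not isolated)
Conditions: MeC(OEt)3 (excess), EtCO2H (cat.), 140 °C, EtOH distilled off
Reagents that add atoms: triethyl orthoacetate, CCOC(C)(OCC)OCC
Why: Johnson–Claisen rearrangement: the ketene acetal rearranges through a chair transition state with the prenyl-bearing carbinol substituent equatorial, which gives the E-trisubstituted side-chain alkene and transfers the R configuration of the C–O bond suprafacially across the E-allyl unit to the new C–C bond, setting the R stereocentre (ring C4 of the target).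

Step 7
Reactants: 14 ethyl (3R,6E,10E)-11-iodo-6,10-dimethyl-3-[(2E)-6-methylhepta-2,5-dien-2-yl]undeca-6,10-dienoate
Product: 15 (3R,6E,10E)-11-iodo-6,10-dimethyl-3-[(2E)-6-methylhepta-2,5-dien-2-yl]undeca-6,10-dienal
Conditions: i-Bu2AlH (1.1 equiv), CH2Cl2, −78 °C; aqueous potassium sodium tartrate
Reagents that add atoms: none
Why: Partial reduction of the ester with i-Bu2AlH at low temperature stops at the tetrahedral aluminium hemiacetal, which gives the aldehyde on work-up, and the stereocentre β to the carbonyl is not epimerisable.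

Step 8
Reactants: 16 methyl diethylphosphonoacetate; 17 tert-butyl acrylate
Product: 18 5-tert-butyl 1-methyl 2-(diethoxyphosphoryl)pentanedioate (racemic)
Conditions: 16 (excess), t-BuOK (cat.), THF, 0 °C → rt
Reagents that add atoms: none
Why: Base-catalysed Michael addition of the doubly stabilised phosphonoacetate carbanion to the acrylate, with the donor in excess to suppress double addition, gives the glutarate-type phosphonate (racemic at a centre that is destroyed later).

Step 9
Reactants: 18 5-tert-butyl 1-methyl 2-(diethoxyphosphoryl)pentanedioate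
Product: 19 4-(diethoxyphosphoryl)-5-methoxy-5-oxopentanoic acid (racemic)
Conditions: CF3CO2H, CH2Cl2, rt
Reagents that add atoms: none
Why: Acidolysis of the tert-butyl ester (loss of 2-methylpropene) frees the carboxylic acid while the methyl ester and the diethyl phosphonate are stable to CF3CO2H at room temperature.

Step 10
Reactants: 15 (3R,6E,10E)-11-iodo-6,10-dimethyl-3-[(2E)-6-methylhepta-2,5-dien-2-yl]undeca-6,10-dienal; 19 4-(diethoxyphosphoryl)-5-methoxy-5-oxopentanoic acid
Product: 20 (4E,7R,10E,14E)-15-iodo-4-(methoxycarbonyl)-10,14-dimethyl-7-[(2E)-6-methylhepta-2,5-dien-2-yl]pentadeca-4,10,14-trienoic acid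
Conditions: 19, LiN(SiMe3)2 (2 equiv per 19), THF, −78 → 0 °C; then 15, 0 °C → rt; cold 1 M HCl work-up
Reagents that add atoms: none
Why: Horner–Wadsworth–Emmons olefination of the carboxylate–phosphonate dianion with the aldehyde gives the thermodynamically preferred E-trisubstituted enoate (β-alkyl trans to CO2Me, as in α-alkyl phosphonoacetates generally) and delivers the free acid directly, leaving the remote stereocentre untouched.

Step 11
Reactants: 20 (4E,7R,10E,14E)-15-iodo-4-(methoxycarbonyl)-10,14-dimethyl-7-[(2E)-6-methylhepta-2,5-dien-2-yl]pentadeca-4,10,14-trienoic acid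
Product: 21 1,3-dioxoisoindolin-2-yl (4E,7R,10E,14E)-15-iodo-4-(methoxycarbonyl)-10,14-dimethyl-7-[(2E)-6-methylhepta-2,5-dien-2-yl]pentadeca-4,10,14-trienoate
Conditions: N-hydroxyphthalimide, N,N′-diisopropylcarbodiimide, DMAP (cat.), CH2Cl2, rt
Reagents that add atoms: N-hydroxyphthalimide, O=C1c2ccccc2C(=O)N1O
Why: Carbodiimide-mediated (Steglich-type) esterification of the only free carboxylic acid with N-hydroxyphthalimide gives the redox-active ester under neutral conditions that leave the enoate, the alkenyl iodide and the skipped diene intact.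

Step 12
Reactants: 21 1,3-dioxoisoindolin-2-yl (4E,7R,10E,14E)-15-iodo-4-(methoxycarbonyl)-10,14-dimethyl-7-[(2E)-6-methylhepta-2,5-dien-2-yl]pentadeca-4,10,14-trienoate
Product: 22 methyl (1E,4R,7E,11E)-7,11-dimethyl-4-[(2E)-6-methylhepta-2,5-dien-2-yl]cyclotetradeca-1,7,11-triene-1-carboxylate
Conditions: NiCl2·6H2O (20 mol %), 2,2′-bipyridine (20 mol %), AgNO3 (30 mol %), LiCl, DMF, undivided cell, Mg anode, reticulated vitreous carbon cathode, constant current, rt; 21 added by syringe pump (final ca. 3 mM)
Reagents that add atoms: none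
Why: Proposed new method: the closest known reaction type is the intermolecular nickel-electrocatalytic decarboxylative alkenylation of primary N-acyloxyphthalimides by E-2-methylalk-1-enyl iodides at a silver-nanoparticle-coated cathode, which forms exactly this kind of C(sp2)–C(sp3) link in linear polyenes; it is run here intramolecularly as a macrocyclisation, a mode that is not established. Cathodically generated zerovalent nickel–bipyridine inserts into the C12–I bond with retention of the E geometry, single-electron reduction of the phthalimide ester expels CO2 and phthalimide anion to leave the primary C13 radical, and capture of that radical by the alkenyl nickel followed by reductive elimination from trivalent nickel forms C12–C13. The 14-membered ring closes by radical capture at the metal and C–C reductive elimination through a 15-membered nickelacycle, not by radical addition to a π bond. No stereocentre is formed: C4 and the other alkenes are spectators and the C11=C12 geometry is carried over from the iodide. The step needs ring closure to outrun oligomerisation, homocoupling and hydrogen-atom capture by the radical; slow addition of 21 to the full catalyst charge keeps the substrate dilute so that its alkenyl iodide is metalated before its ester is reduced, and the three E-trisubstituted alkenes together with the cis-related ring arms at C1=C2 restrict the chain. The redox-active ester is reduced at a much less negative potential than the enoate, and the C13 radical has no fast cyclisation channel (only 3-exo or 4-endo attack on C1=C2).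

Compound list
1 | geranyl bromide, (2E)-1-bromo-3,7-dimethylocta-2,6-diene | CC(C)=CCC/C(C)=C/CBr | starting material
2 | 1-(trimethylsilyl)propyne | CC#C[Si](C)(C)C | starting material
3 | trimethyl[(5E)-6,10-dimethylundeca-5,9-dien-1-yn-1-yl]silane | CC(C)=CCC/C(C)=C/CCC#C[Si](C)(C)C | intermediate (not isolated)
4 | (5E)-6,10-dimethylundeca-5,9-dien-1-yne | CC(C)=CCC/C(C)=C/CCC#C | intermediate
5 | dimethyl[(1E,5E)-2,6,10-trimethylundeca-1,5,9-trien-1-yl]alane | CC(C)=CCC/C(C)=C/CC/C(C)=C/[Al](C)C | intermediate (not isolated)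
6 | (1E,5E)-1-iodo-2,6,10-trimethylundeca-1,5,9-triene | CC(C)=CCC/C(C)=C/CC/C(C)=C/I | intermediate
7 | (2E,6E,10E)-11-iodo-2,6,10-trimethylundeca-2,6,10-trien-1-ol | OC/C(C)=C/CC/C(C)=C/CC/C(C)=C/I | intermediate (not isolated)
8 | (2E,6E,10E)-11-iodo-2,6,10-trimethylundeca-2,6,10-trienal | O=C/C(C)=C/CC/C(C)=C/CC/C(C)=C/I | intermediate
9 | bis(isopinocampheyl)borinate ester of 10 (O–B(Ipc)2, Ipc from (−)-α-pinene) | C=CC[C@@H](OB([C@@H]1[C@@H](C)[C@@H]2C[C@H](C1)C2(C)C)[C@@H]1[C@@H](C)[C@@H]2C[C@H](C1)C2(C)C)/C(C)=C/CC/C(C)=C/CC/C(C)=C/I | intermediate (not isolated)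
10 | (4R,5E,9E,13E)-14-iodo-5,9,13-trimethyltetradeca-1,5,9,13-tetraen-4-ol | C=CC[C@@H](O)/C(C)=C/CC/C(C)=C/CC/C(C)=C/I | intermediate
11 | (5R,6E,10E,14E)-15-iodo-2,6,10,14-tetramethylpentadeca-2,6,10,14-tetraen-5-ol | CC(C)=CC[C@@H](O)/C(C)=C/CC/C(C)=C/CC/C(C)=C/I | intermediate
12 | mixed orthoacetate of 11 (1,1-diethoxyethyl ether) | CC(C)=CC[C@@H](OC(C)(OCC)OCC)/C(C)=C/CC/C(C)=C/CC/C(C)=C/I | intermediate (not isolated)
13 | ketene acetal of 11 (1-ethoxyvinyl ether) | CC(C)=CC[C@@H](OC(=C)OCC)/C(C)=C/CC/C(C)=C/CC/C(C)=C/I | intermediate (not isolated)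
14 | ethyl (3R,6E,10E)-11-iodo-6,10-dimethyl-3-[(2E)-6-methylhepta-2,5-dien-2-yl]undeca-6,10-dienoate | CCOC(=O)C[C@H](/C(C)=C/CC=C(C)C)CC/C(C)=C/CC/C(C)=C/I | intermediate
15 | (3R,6E,10E)-11-iodo-6,10-dimethyl-3-[(2E)-6-methylhepta-2,5-dien-2-yl]undeca-6,10-dienal | O=CC[C@H](/C(C)=C/CC=C(C)C)CC/C(C)=C/CC/C(C)=C/I | intermediate
16 | methyl diethylphosphonoacetate | CCOP(=O)(CC(=O)OC)OCC | starting material
17 | tert-butyl acrylate | C=CC(=O)OC(C)(C)C | starting material
18 | 5-tert-butyl 1-methyl 2-(diethoxyphosphoryl)pentanedioate (racemic) | CCOP(=O)(OCC)C(CCC(=O)OC(C)(C)C)C(=O)OC | intermediate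
19 | 4-(diethoxyphosphoryl)-5-methoxy-5-oxopentanoic acid (racemic) | CCOP(=O)(OCC)C(CCC(=O)O)C(=O)OC | intermediate
20 | (4E,7R,10E,14E)-15-iodo-4-(methoxycarbonyl)-10,14-dimethyl-7-[(2E)-6-methylhepta-2,5-dien-2-yl]pentadeca-4,10,14-trienoic acid | COC(=O)/C(CCC(=O)O)=C/C[C@H](/C(C)=C/CC=C(C)C)CC/C(C)=C/CC/C(C)=C/I | intermediate
21 | N-hydroxyphthalimide ester of 20 | COC(=O)/C(CCC(=O)ON1C(=O)c2ccccc2C1=O)=C/C[C@H](/C(C)=C/CC=C(C)C)CC/C(C)=C/CC/C(C)=C/I | intermediate
22 | methyl (1E,4R,7E,11E)-7,11-dimethyl-4-[(2E)-6-methylhepta-2,5-dien-2-yl]cyclotetradeca-1,7,11-triene-1-carboxylate | COC(=O)/C1=C/C[C@H](/C(C)=C/CC=C(C)C)CC/C(C)=C/CC/C(C)=C/CC1 | target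

Total step count: 12. Longest linear sequence: 10 steps (steps 1–7 and 10–12, from geranyl bromide); steps 8 and 9 form the side branch.

Steps most likely to fail

Step 12 (proposed new method). Oligomerisation, and loss of the C13 radical by hydrogen-atom capture before it reaches the nickel centre, may outrun ring closure. The fallback uses known chemistry and forms the same bond by a two-electron pathway. Setting out from 21, photochemical decarboxylative borylation (B2cat2, DMAc, blue light, rt) should give the catechol boronate F1, which is transesterified in the same flask (pinacol, Et3N) to the pinacol boronate F2. An intramolecular B-alkyl Suzuki–Miyaura macrocyclisation (Pd(OAc)2, RuPhos, aqueous K3PO4, toluene, 80 °C, slow addition) then joins C13 to C12 and comes back to the route at 22.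

Step 3. Poor site selectivity between the terminal and the internal trisubstituted alkene, together with over-oxidation, may leave little of the terminal E-oxidation product. The fallback sets out from 6: terminal-selective bromohydrin formation (NBS, THF/H2O, 0 °C) should give the bromohydrin F3, and K2CO3/MeOH closes it to the terminal epoxide F4. H5IO6 (THF/Et2O) cleaves the epoxide to the trisnor aldehyde F5, and a Wittig reaction with the stabilised ylide 2-(triphenylphosphoranylidene)propanal (toluene, 90 °C) rebuilds the E-2-methyl enal, coming back at 8.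

Step 10. Slow olefination by the poorly soluble dianion and erosion of E selectivity may occur. The fallback sets out from 15 and 18: a mono-anion Horner–Wadsworth–Emmons reaction (NaH, THF, 0 °C → rt) should give the tert-butyl methyl diester F6. Buffered silyl triflate cleavage (Me3SiOSO2CF3, 2,6-lutidine, CH2Cl2, 0 °C) converts the tert-butyl ester into the trimethylsilyl ester F7, which is hydrolysed on aqueous work-up, coming back at 20.

Further compounds
F1 | step 12 | methyl (2E,5R,8E,12E)-2-[2-(1,3,2-benzodioxaborol-2-yl)ethyl]-13-iodo-8,12-dimethyl-5-[(2E)-6-methylhepta-2,5-dien-2-yl]trideca-2,8,12-trienoate | COC(=O)/C(CCB1Oc2ccccc2O1)=C/C[C@H](/C(C)=C/CC=C(C)C)CC/C(C)=C/CC/C(C)=C/I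
F2 | step 12 | methyl (2E,5R,8E,12E)-13-iodo-8,12-dimethyl-5-[(2E)-6-methylhepta-2,5-dien-2-yl]-2-[2-(4,4,5,5-tetramethyl-1,3,2-dioxaborolan-2-yl)ethyl]trideca-2,8,12-trienoate | COC(=O)/C(CCB1OC(C)(C)C(C)(C)O1)=C/C[C@H](/C(C)=C/CC=C(C)C)CC/C(C)=C/CC/C(C)=C/I
F3 | step 3 | (6E,10E)-3-bromo-11-iodo-2,6,10-trimethylundeca-6,10-dien-2-ol (racemic) | CC(C)(O)C(Br)CC/C(C)=C/CC/C(C)=C/I
F4 | step 3 | 3-[(3E,7E)-8-iodo-3,7-dimethylocta-3,7-dien-1-yl]-2,2-dimethyloxirane (racemic) | CC1(C)OC1CC/C(C)=C/CC/C(C)=C/I
F5 | step 3 | (4E,8E)-9-iodo-4,8-dimethylnona-4,8-dienal | O=CCC/C(C)=C/CC/C(C)=C/I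
F6 | step 10 | tert-butyl (4E,7R,10E,14E)-15-iodo-4-(methoxycarbonyl)-10,14-dimethyl-7-[(2E)-6-methylhepta-2,5-dien-2-yl]pentadeca-4,10,14-trienoate | COC(=O)/C(CCC(=O)OC(C)(C)C)=C/C[C@H](/C(C)=C/CC=C(C)C)CC/C(C)=C/CC/C(C)=C/I
F7 | step 10 | trimethylsilyl (4E,7R,10E,14E)-15-iodo-4-(methoxycarbonyl)-10,14-dimethyl-7-[(2E)-6-methylhepta-2,5-dien-2-yl]pentadeca-4,10,14-trienoate | COC(=O)/C(CCC(=O)O[Si](C)(C)C)=C/C[C@H](/C(C)=C/CC=C(C)C)CC/C(C)=C/CC/C(C)=C/I
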